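Retrosynthesis: the fifteen methyl ethers come off first, then the chain G–F–E–D–C–B–A is cut at its six diaryl ether oxygens, and in each of rings A, B, D and F the ring bonds C2–C3 and C5–C6 are cut as well, so that each of these rings becomes an aryloxymalonate plus dimethyl 3-oxopentanedioate.
Enabling feature: in ring F, C4 carries the ether oxygen to ring G between the hydroxylated carbons C3 and C5, and C1 carries the third oxygen; this 1,3,5-trioxygenated ring is the fold of a tri-β-carbonyl chain, and rings D, B and A repeat it.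
Forward: ring G is bought as 3,4,5-trimethoxyphenol and O-alkylated with chloromalonate; ring F is closed by a double Claisen condensation with the keto diester, its C3 and C5 hydroxyls are methylated, and both ester groups are removed to free the C1 phenol.
That phenol is joined to ring E by Ullmann coupling with 2-bromo-3,4,5-trimethoxybenzaldehyde, and Dakin oxidation turns the formyl group into the next phenol; the same cycle then gives rings D (closed), C (coupled), B (closed) and A (closed).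
The rings appear in the order G, F, E, D, C, B, A, and BBr3 finally frees all eighteen hydroxyls.
The target is achiral and has no stereocentre, so no stereochemistry has to be set.

Key step: step 2

Remark: rings are lettered A to G as written in the target SMILES (ring A is the 2,4,6-trihydroxyphenoxy end, ring G the 3,4,5-trihydroxyphenyl end), each ring is numbered from its first-written atom, and 2, 4 and 10 are assumed to be bought.
Notation: GF-yl = 3,5-dimethoxy-4-(3,4,5-trimethoxyphenoxy)phenyl; GFE-yl = 3,4,5-trimethoxy-2-(GF-yloxy)phenyl; GFED-yl = 3,5-dimethoxy-4-(GFE-yloxy)phenyl; GFEDC-yl = 3,4,5-trimethoxy-2-(GFED-yloxy)phenyl; GFEDCB-yl = 3,5-dimethoxy-4-(GFEDC-yloxy)phenyl.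

Step 1
Reactants: 1 3,4,5-trimethoxyphenol; 2 dimethyl 2-chloropropanedioate (dimethyl chloromalonate)
Product: 3 dimethyl 2-(3,4,5-trimethoxyphenoxy)propanedioate
Conditions: K2CO3 (1.5 equiv), acetone, reflux
Reagents that add atoms: none
Why: Williamson-type SN2 O-alkylation of the phenoxide by the doubly activated alkyl chloride is the standard entry to 2-aryloxymalonates, and the chloride is chosen over the bromide because the bromide could brominate the electron-rich ring.

Step 2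
Reactants: 3 dimethyl 2-(3,4,5-trimethoxyphenoxy)propanedioate; 4 dimethyl 3-oxopentanedioate
Product: 6 dimethyl 2,4,6-trihydroxy-5-(3,4,5-trimethoxyphenoxy)benzene-1,3-dicarboxylate, via acyclic Claisen adduct 5 (not isolated)
Conditions: NaOMe (2.2 equiv), MeOH then toluene, 110 °C with distillation of MeOH, 4 added slowly to 3 (1.5 equiv); then 2 M HCl
Reagents that add atoms: none
Why: The enolate formed from 4 and NaOMe adds through one methylene carbon to an ester carbonyl of 3 and expels methoxide (intermolecular Claisen condensation, ring F bond C2–C3), giving the acyclic adduct 5. The other methylene carbon of the former keto diester then closes ring F through a 6-exo-trig Dieckmann-type attack on the remaining malonate ester carbonyl (bond C5–C6); loss of the second methanol and enolisation of the cyclohexanetrione give the arene, which is held as its phenoxide and so pulls the sequence forward. The closest known reaction type is the alkoxide-mediated condensation of malonic esters with 3-oxoglutaric esters to phloroglucinol dicarboxylates, and 2-aryloxymalonates are established double acylating agents under alkoxide conditions in pyrimidinediol syntheses with amidines. No stereocentre is formed. The step needs carbon rather than oxygen acylation and cross- rather than self-condensation of 4: both nucleophilic carbons of 4 are doubly activated methylenes, the reversible methoxide conditions let O-acylated and non-aromatisable adducts revert while only the all-carbon triketone is drained off by aromatisation, and slow addition of 4 to an excess of 3 keeps self-condensation down. The ether carbon C4, flanked by two oxygenated carbons, is thus never made by a hindered C–O coupling.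

Step 3
Reactants: 6 dimethyl 2,4,6-trihydroxy-5-(3,4,5-trimethoxyphenoxy)benzene-1,3-dicarboxylate
Product: 7 dimethyl 2-hydroxy-4,6-dimethoxy-5-(3,4,5-trimethoxyphenoxy)benzene-1,3-dicarboxylate
Conditions: MeI (2.1 equiv), K2CO3 (2.1 equiv), acetone, 40 °C
Reagents that add atoms: iodomethane, CI
Why: Chelation-controlled partial Williamson O-methylation: the ring F C1 hydroxyl lies between two ester carbonyls, is hydrogen-bonded whichever way the esters turn and is the most shielded, so two equivalents of iodomethane should cap the C3 and C5 hydroxyls first, by analogy with 2,4-diacylphloroglucinols whose hydroxyl between the carbonyls is alkylated last; no ring C–H is left for C-methylation.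

Step 4
Reactants: 7 dimethyl 2-hydroxy-4,6-dimethoxy-5-(3,4,5-trimethoxyphenoxy)benzene-1,3-dicarboxylate
Product: 9 3,5-dimethoxy-4-(3,4,5-trimethoxyphenoxy)phenol (GF-ol), via dicarboxylic acid 8 (not isolated)
Conditions: KOH, DMSO–H2O, 100 °C; then 3 M HCl, 60 °C
Reagents that add atoms: none
Why: Saponification followed by acid-promoted protodecarboxylation, which is easy here because each carboxyl sits ortho or para to three ring oxygens (ipso protonation), unmasks the ring F C1 phenol between two C–H positions.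

Step 5
Reactants: 9 3,5-dimethoxy-4-(3,4,5-trimethoxyphenoxy)phenol (GF-ol); 10 2-bromo-3,4,5-trimethoxybenzaldehyde
Product: 11 3,4,5-trimethoxy-2-(GF-yloxy)benzaldehyde
Conditions: CuI (10 mol%), N,N-dimethylglycine (30 mol%), Cs2CO3, 1,4-dioxane, 100 °C
Reagents that add atoms: none
Why: Ullmann diaryl ether coupling in which the unhindered, electron-rich phenoxide replaces bromide at a C–Br bond that the ortho formyl group activates, so ring E arrives with its future C1 oxygen masked as the aldehyde.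

Step 6
Reactants: 11 3,4,5-trimethoxy-2-(GF-yloxy)benzaldehyde
Product: 13 3,4,5-trimethoxy-2-(GF-yloxy)phenol (GFE-ol), via aryl formate 12 (not isolated)
Conditions: mCPBA, CH2Cl2, 0 °C to rt; then MeOH, HCl (cat.), rt
Reagents that add atoms: 3-chloroperoxybenzoic acid (mCPBA), OOC(=O)c1cccc(Cl)c1
Why: Dakin-type Baeyer–Villiger oxidation in which the electron-rich aryl group (ortho aryloxy, para methoxy) migrates to give the aryl formate, which acid methanolysis cleaves to the ring E C1 phenol.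

Step 7
Reactants: 13 3,4,5-trimethoxy-2-(GF-yloxy)phenol (GFE-ol); 2 dimethyl 2-chloropropanedioate
Product: 14 dimethyl 2-(GFE-yloxy)propanedioate
Conditions: K2CO3 (1.5 equiv), acetone, reflux
Reagents that add atoms: none
Why: Williamson O-alkylation as in step 1; the SN2 centre lies on the small chloromalonate, so the ortho aryloxy group of the phenol should not hinder it.

Step 8
Reactants: 14 dimethyl 2-(GFE-yloxy)propanedioate; 4 dimethyl 3-oxopentanedioate
Product: 16 dimethyl 2,4,6-trihydroxy-5-(GFE-yloxy)benzene-1,3-dicarboxylate, via acyclic Claisen adduct 15 (not isolated)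
Conditions: NaOMe (2.2 equiv), MeOH then toluene, 110 °C with distillation of MeOH, 4 added slowly to 14 (1.5 equiv); then 2 M HCl
Reagents that add atoms: none
Why: Claisen–Dieckmann benzannulation as in step 2, here forming ring D bonds C2–C3 and C5–C6 around the ether oxygen of ring E, so that the crowded D C4–O bond never has to be made by coupling.

Step 9
Reactants: 16 dimethyl 2,4,6-trihydroxy-5-(GFE-yloxy)benzene-1,3-dicarboxylate
Product: 17 dimethyl 2-hydroxy-4,6-dimethoxy-5-(GFE-yloxy)benzene-1,3-dicarboxylate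
Conditions: MeI (2.1 equiv), K2CO3 (2.1 equiv), acetone, 40 °C
Reagents that add atoms: iodomethane, CI
Why: Chelation-controlled partial O-methylation as in step 3, which should leave the ring D C1 hydroxyl between the two esters free.

Step 10
Reactants: 17 dimethyl 2-hydroxy-4,6-dimethoxy-5-(GFE-yloxy)benzene-1,3-dicarboxylate
Product: 19 3,5-dimethoxy-4-(GFE-yloxy)phenol (GFED-ol), via dicarboxylic acid 18 (not isolated)
Conditions: KOH, DMSO–H2O, 100 °C; then 3 M HCl, 60 °C
Reagents that add atoms: none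
Why: Saponification and acid protodecarboxylation as in step 4 give the ring D C1 phenol.

Step 11
Reactants: 19 3,5-dimethoxy-4-(GFE-yloxy)phenol (GFED-ol); 10 2-bromo-3,4,5-trimethoxybenzaldehyde
Product: 20 3,4,5-trimethoxy-2-(GFED-yloxy)benzaldehyde
Conditions: CuI (10 mol%), N,N-dimethylglycine (30 mol%), Cs2CO3, 1,4-dioxane, 100 °C
Reagents that add atoms: none
Why: Ullmann diaryl ether coupling as in step 5 introduces ring C as its ortho-formyl precursor at an unhindered phenol.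

Step 12
Reactants: 20 3,4,5-trimethoxy-2-(GFED-yloxy)benzaldehyde
Product: 22 3,4,5-trimethoxy-2-(GFED-yloxy)phenol (GFEDC-ol), via aryl formate 21 (not isolated)
Conditions: mCPBA, CH2Cl2, 0 °C to rt; then MeOH, HCl (cat.), rt
Reagents that add atoms: 3-chloroperoxybenzoic acid (mCPBA), OOC(=O)c1cccc(Cl)c1
Why: Dakin-type Baeyer–Villiger oxidation and formate methanolysis as in step 6 give the ring C C1 phenol.

Step 13
Reactants: 22 3,4,5-trimethoxy-2-(GFED-yloxy)phenol (GFEDC-ol); 2 dimethyl 2-chloropropanedioate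
Product: 23 dimethyl 2-(GFEDC-yloxy)propanedioate
Conditions: K2CO3 (1.5 equiv), acetone, reflux
Reagents that add atoms: none
Why: Williamson O-alkylation as in steps 1 and 7.

Step 14
Reactants: 23 dimethyl 2-(GFEDC-yloxy)propanedioate; 4 dimethyl 3-oxopentanedioate
Product: 25 dimethyl 2,4,6-trihydroxy-5-(GFEDC-yloxy)benzene-1,3-dicarboxylate, via acyclic Claisen adduct 24 (not isolated)
Conditions: NaOMe (2.2 equiv), MeOH then toluene, 110 °C with distillation of MeOH, 4 added slowly to 23 (1.5 equiv); then 2 M HCl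
Reagents that add atoms: none
Why: Claisen–Dieckmann benzannulation as in step 2, forming ring B bonds C2–C3 and C5–C6.

Step 15
Reactants: 25 dimethyl 2,4,6-trihydroxy-5-(GFEDC-yloxy)benzene-1,3-dicarboxylate
Product: 26 dimethyl 2-hydroxy-4,6-dimethoxy-5-(GFEDC-yloxy)benzene-1,3-dicarboxylate
Conditions: MeI (2.1 equiv), K2CO3 (2.1 equiv), acetone, 40 °C
Reagents that add atoms: iodomethane, CI
Why: Chelation-controlled partial O-methylation as in step 3, which should leave the ring B C1 hydroxyl free.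

Step 16
Reactants: 26 dimethyl 2-hydroxy-4,6-dimethoxy-5-(GFEDC-yloxy)benzene-1,3-dicarboxylate
Product: 28 3,5-dimethoxy-4-(GFEDC-yloxy)phenol (GFEDCB-ol), via dicarboxylic acid 27 (not isolated)
Conditions: KOH, DMSO–H2O, 100 °C; then 3 M HCl, 60 °C
Reagents that add atoms: none
Why: Saponification and acid protodecarboxylation as in step 4 give the ring B C1 phenol.

Step 17
Reactants: 28 3,5-dimethoxy-4-(GFEDC-yloxy)phenol (GFEDCB-ol); 2 dimethyl 2-chloropropanedioate
Product: 29 dimethyl 2-(GFEDCB-yloxy)propanedioate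
Conditions: K2CO3 (1.5 equiv), acetone, reflux
Reagents that add atoms: none
Why: Williamson O-alkylation as in step 1, here at a phenol with two free ortho positions.

Step 18
Reactants: 29 dimethyl 2-(GFEDCB-yloxy)propanedioate; 4 dimethyl 3-oxopentanedioate
Product: 31 dimethyl 2,4,6-trihydroxy-5-(GFEDCB-yloxy)benzene-1,3-dicarboxylate, via acyclic Claisen adduct 30 (not isolated)
Conditions: NaOMe (2.2 equiv), MeOH then toluene, 110 °C with distillation of MeOH, 4 added slowly to 29 (1.5 equiv); then 2 M HCl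
Reagents that add atoms: none
Why: Claisen–Dieckmann benzannulation as in step 2 forms ring A, whose three hydroxyls are all wanted free, so no differentiation is needed.

Step 19
Reactants: 31 dimethyl 2,4,6-trihydroxy-5-(GFEDCB-yloxy)benzene-1,3-dicarboxylate
Product: 33 2-(GFEDCB-yloxy)benzene-1,3,5-triol, via dicarboxylic acid 32 (not isolated)
Conditions: KOH, MeOH–H2O, reflux, argon; then 3 M HCl, 50 °C
Reagents that add atoms: none
Why: Saponification and protodecarboxylation of a phloroglucinol dicarboxylate, which loses both carboxyl groups on gentle warming in acid, with argon protecting the electron-rich triol.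

Step 20
Reactants: 33 2-(GFEDCB-yloxy)benzene-1,3,5-triol
Product: 34 CNP0292517.0
Conditions: BBr3 (30 equiv), CH2Cl2, −78 °C to rt; then H2O, 0 °C, argon
Reagents that add atoms: none
Why: Exhaustive aryl methyl ether cleavage with BBr3 (boron coordination, bromide attack on the methyl groups, hydrolysis of the aryl borates) should free all fifteen masked hydroxyls, since diaryl ether bonds are inert to this reagent.

Compound list
1 | 3,4,5-trimethoxyphenol | COc1cc(O)cc(OC)c1OC | starting material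
2 | dimethyl 2-chloropropanedioate (dimethyl chloromalonate) | COC(=O)C(Cl)C(=O)OC | starting material
3 | dimethyl 2-(3,4,5-trimethoxyphenoxy)propanedioate | COC(=O)C(Oc1cc(OC)c(OC)c(OC)c1)C(=O)OC | intermediate
4 | dimethyl 3-oxopentanedioate | COC(=O)CC(=O)CC(=O)OC | starting material
5 | dimethyl 4-(methoxycarbonyl)-3,5-dioxo-2-(3,4,5-trimethoxyphenoxy)heptanedioate (acyclic Claisen adduct; enolisable mixture of stereoisomers) | COC(=O)CC(=O)C(C(=O)OC)C(=O)C(Oc1cc(OC)c(OC)c(OC)c1)C(=O)OC | intermediate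
6 | dimethyl 2,4,6-trihydroxy-5-(3,4,5-trimethoxyphenoxy)benzene-1,3-dicarboxylate | COC(=O)c1c(O)c(C(=O)OC)c(O)c(Oc2cc(OC)c(OC)c(OC)c2)c1O | intermediate
7 | dimethyl 2-hydroxy-4,6-dimethoxy-5-(3,4,5-trimethoxyphenoxy)benzene-1,3-dicarboxylate | COC(=O)c1c(O)c(C(=O)OC)c(OC)c(Oc2cc(OC)c(OC)c(OC)c2)c1OC | intermediate
8 | 2-hydroxy-4,6-dimethoxy-5-(3,4,5-trimethoxyphenoxy)benzene-1,3-dicarboxylic acid | OC(=O)c1c(O)c(C(=O)O)c(OC)c(Oc2cc(OC)c(OC)c(OC)c2)c1OC | intermediate
9 | 3,5-dimethoxy-4-(3,4,5-trimethoxyphenoxy)phenol (GF-ol) | COc1cc(O)cc(OC)c1Oc1cc(OC)c(OC)c(OC)c1 | intermediate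
10 | 2-bromo-3,4,5-trimethoxybenzaldehyde | COc1cc(C=O)c(Br)c(OC)c1OC | starting material
11 | 3,4,5-trimethoxy-2-(GF-yloxy)benzaldehyde | O=Cc1cc(OC)c(OC)c(OC)c1Oc1cc(OC)c(Oc2cc(OC)c(OC)c(OC)c2)c(OC)c1 | intermediate
12 | 3,4,5-trimethoxy-2-(GF-yloxy)phenyl formate | O=COc1cc(OC)c(OC)c(OC)c1Oc1cc(OC)c(Oc2cc(OC)c(OC)c(OC)c2)c(OC)c1 | intermediate
13 | 3,4,5-trimethoxy-2-(GF-yloxy)phenol (GFE-ol) | Oc1cc(OC)c(OC)c(OC)c1Oc1cc(OC)c(Oc2cc(OC)c(OC)c(OC)c2)c(OC)c1 | intermediate
14 | dimethyl 2-(GFE-yloxy)propanedioate | COC(=O)C(Oc1cc(OC)c(OC)c(OC)c1Oc1cc(OC)c(Oc2cc(OC)c(OC)c(OC)c2)c(OC)c1)C(=O)OC | intermediate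
15 | dimethyl 2-(GFE-yloxy)-4-(methoxycarbonyl)-3,5-dioxoheptanedioate (acyclic Claisen adduct; enolisable mixture of stereoisomers) | COC(=O)CC(=O)C(C(=O)OC)C(=O)C(Oc1cc(OC)c(OC)c(OC)c1Oc1cc(OC)c(Oc2cc(OC)c(OC)c(OC)c2)c(OC)c1)C(=O)OC | intermediate
16 | dimethyl 2,4,6-trihydroxy-5-(GFE-yloxy)benzene-1,3-dicarboxylate | COC(=O)c1c(O)c(C(=O)OC)c(O)c(Oc2cc(OC)c(OC)c(OC)c2Oc2cc(OC)c(Oc3cc(OC)c(OC)c(OC)c3)c(OC)c2)c1O | intermediate
17 | dimethyl 2-hydroxy-4,6-dimethoxy-5-(GFE-yloxy)benzene-1,3-dicarboxylate | COC(=O)c1c(O)c(C(=O)OC)c(OC)c(Oc2cc(OC)c(OC)c(OC)c2Oc2cc(OC)c(Oc3cc(OC)c(OC)c(OC)c3)c(OC)c2)c1OC | intermediate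
18 | 2-hydroxy-4,6-dimethoxy-5-(GFE-yloxy)benzene-1,3-dicarboxylic acid | OC(=O)c1c(O)c(C(=O)O)c(OC)c(Oc2cc(OC)c(OC)c(OC)c2Oc2cc(OC)c(Oc3cc(OC)c(OC)c(OC)c3)c(OC)c2)c1OC | intermediate
19 | 3,5-dimethoxy-4-(GFE-yloxy)phenol (GFED-ol) | COc1cc(O)cc(OC)c1Oc1cc(OC)c(OC)c(OC)c1Oc1cc(OC)c(Oc2cc(OC)c(OC)c(OC)c2)c(OC)c1 | intermediate
20 | 3,4,5-trimethoxy-2-(GFED-yloxy)benzaldehyde | O=Cc1cc(OC)c(OC)c(OC)c1Oc1cc(OC)c(Oc2cc(OC)c(OC)c(OC)c2Oc2cc(OC)c(Oc3cc(OC)c(OC)c(OC)c3)c(OC)c2)c(OC)c1 | intermediate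
21 | 3,4,5-trimethoxy-2-(GFED-yloxy)phenyl formate | O=COc1cc(OC)c(OC)c(OC)c1Oc1cc(OC)c(Oc2cc(OC)c(OC)c(OC)c2Oc2cc(OC)c(Oc3cc(OC)c(OC)c(OC)c3)c(OC)c2)c(OC)c1 | intermediate
22 | 3,4,5-trimethoxy-2-(GFED-yloxy)phenol (GFEDC-ol) | Oc1cc(OC)c(OC)c(OC)c1Oc1cc(OC)c(Oc2cc(OC)c(OC)c(OC)c2Oc2cc(OC)c(Oc3cc(OC)c(OC)c(OC)c3)c(OC)c2)c(OC)c1 | intermediate
23 | dimethyl 2-(GFEDC-yloxy)propanedioate | COC(=O)C(Oc1cc(OC)c(OC)c(OC)c1Oc1cc(OC)c(Oc2cc(OC)c(OC)c(OC)c2Oc2cc(OC)c(Oc3cc(OC)c(OC)c(OC)c3)c(OC)c2)c(OC)c1)C(=O)OC | intermediate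
24 | dimethyl 2-(GFEDC-yloxy)-4-(methoxycarbonyl)-3,5-dioxoheptanedioate (acyclic Claisen adduct; enolisable mixture of stereoisomers) | COC(=O)CC(=O)C(C(=O)OC)C(=O)C(Oc1cc(OC)c(OC)c(OC)c1Oc1cc(OC)c(Oc2cc(OC)c(OC)c(OC)c2Oc2cc(OC)c(Oc3cc(OC)c(OC)c(OC)c3)c(OC)c2)c(OC)c1)C(=O)OC | intermediate
25 | dimethyl 2,4,6-trihydroxy-5-(GFEDC-yloxy)benzene-1,3-dicarboxylate | COC(=O)c1c(O)c(C(=O)OC)c(O)c(Oc2cc(OC)c(OC)c(OC)c2Oc2cc(OC)c(Oc3cc(OC)c(OC)c(OC)c3Oc3cc(OC)c(Oc4cc(OC)c(OC)c(OC)c4)c(OC)c3)c(OC)c2)c1O | intermediate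
26 | dimethyl 2-hydroxy-4,6-dimethoxy-5-(GFEDC-yloxy)benzene-1,3-dicarboxylate | COC(=O)c1c(O)c(C(=O)OC)c(OC)c(Oc2cc(OC)c(OC)c(OC)c2Oc2cc(OC)c(Oc3cc(OC)c(OC)c(OC)c3Oc3cc(OC)c(Oc4cc(OC)c(OC)c(OC)c4)c(OC)c3)c(OC)c2)c1OC | intermediate
27 | 2-hydroxy-4,6-dimethoxy-5-(GFEDC-yloxy)benzene-1,3-dicarboxylic acid | OC(=O)c1c(O)c(C(=O)O)c(OC)c(Oc2cc(OC)c(OC)c(OC)c2Oc2cc(OC)c(Oc3cc(OC)c(OC)c(OC)c3Oc3cc(OC)c(Oc4cc(OC)c(OC)c(OC)c4)c(OC)c3)c(OC)c2)c1OC | intermediate
28 | 3,5-dimethoxy-4-(GFEDC-yloxy)phenol (GFEDCB-ol) | COc1cc(O)cc(OC)c1Oc1cc(OC)c(OC)c(OC)c1Oc1cc(OC)c(Oc2cc(OC)c(OC)c(OC)c2Oc2cc(OC)c(Oc3cc(OC)c(OC)c(OC)c3)c(OC)c2)c(OC)c1 | intermediate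
29 | dimethyl 2-(GFEDCB-yloxy)propanedioate | COC(=O)C(Oc1cc(OC)c(Oc2cc(OC)c(OC)c(OC)c2Oc2cc(OC)c(Oc3cc(OC)c(OC)c(OC)c3Oc3cc(OC)c(Oc4cc(OC)c(OC)c(OC)c4)c(OC)c3)c(OC)c2)c(OC)c1)C(=O)OC | intermediate
30 | dimethyl 2-(GFEDCB-yloxy)-4-(methoxycarbonyl)-3,5-dioxoheptanedioate (acyclic Claisen adduct; enolisable mixture of stereoisomers) | COC(=O)CC(=O)C(C(=O)OC)C(=O)C(Oc1cc(OC)c(Oc2cc(OC)c(OC)c(OC)c2Oc2cc(OC)c(Oc3cc(OC)c(OC)c(OC)c3Oc3cc(OC)c(Oc4cc(OC)c(OC)c(OC)c4)c(OC)c3)c(OC)c2)c(OC)c1)C(=O)OC | intermediate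
31 | dimethyl 2,4,6-trihydroxy-5-(GFEDCB-yloxy)benzene-1,3-dicarboxylate | COC(=O)c1c(O)c(C(=O)OC)c(O)c(Oc2cc(OC)c(Oc3cc(OC)c(OC)c(OC)c3Oc3cc(OC)c(Oc4cc(OC)c(OC)c(OC)c4Oc4cc(OC)c(Oc5cc(OC)c(OC)c(OC)c5)c(OC)c4)c(OC)c3)c(OC)c2)c1O | intermediate
32 | 2,4,6-trihydroxy-5-(GFEDCB-yloxy)benzene-1,3-dicarboxylic acid | OC(=O)c1c(O)c(C(=O)O)c(O)c(Oc2cc(OC)c(Oc3cc(OC)c(OC)c(OC)c3Oc3cc(OC)c(Oc4cc(OC)c(OC)c(OC)c4Oc4cc(OC)c(Oc5cc(OC)c(OC)c(OC)c5)c(OC)c4)c(OC)c3)c(OC)c2)c1O | intermediate
33 | 2-(GFEDCB-yloxy)benzene-1,3,5-triol (pentadeca-O-methyl ether of the target) | Oc1cc(O)c(Oc2cc(OC)c(Oc3cc(OC)c(OC)c(OC)c3Oc3cc(OC)c(Oc4cc(OC)c(OC)c(OC)c4Oc4cc(OC)c(Oc5cc(OC)c(OC)c(OC)c5)c(OC)c4)c(OC)c3)c(OC)c2)c(O)c1 | intermediate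
34 | CNP0292517.0 (heptameric phlorotannin with eighteen free hydroxyls, no stereocentre) | Oc1cc(O)c(Oc2cc(O)c(Oc3cc(O)c(O)c(O)c3Oc3cc(O)c(Oc4cc(O)c(O)c(O)c4Oc4cc(O)c(Oc5cc(O)c(O)c(O)c5)c(O)c4)c(O)c3)c(O)c2)c(O)c1 | target

Total step count: 20. Longest linear sequence: 20 steps (1 to 34); the route is fully linear, with 2, 4 and 10 fed in repeatedly.

Steps most likely to fail

1. Step 2 (the same risk recurs in steps 8, 14 and 18). The cross-acylation may be outrun by self-condensation of 4. It may also stall because 3 sits largely as its unreactive enolate, or the adduct may close through oxygen to a pyranone that does not revert fast enough. Fallback: split the annulation into two known operations with a more reactive acyl donor. Setting out from 3, one ester is hydrolysed (KOH, 1 equiv, MeOH, 0 °C; then HCl) to 3-methoxy-3-oxo-2-(3,4,5-trimethoxyphenoxy)propanoic acid F1 (racemic), which oxalyl chloride (cat. DMF, CH2Cl2) turns into methyl 3-chloro-3-oxo-2-(3,4,5-trimethoxyphenoxy)propanoate F2. The acid chloride acylates 4 on carbon under soft enolisation (MgCl2, Et3N, MeCN, 0 °C) to give 5, which is isolated this time. NaOMe in MeOH at reflux then closes ring F by Dieckmann condensation and aromatisation, and the route is rejoined at 6.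

2. Step 3 (recurs in steps 9 and 15). The three hydroxyls may not be told apart well enough: methylation may reach the hydroxyl between the esters, or run on to the trimethyl ether. Fallback: differentiate after decarboxylation by sterics instead of chelation. Setting out from 6, hydrolysis (KOH, H2O, reflux, argon) gives 2,4,6-trihydroxy-5-(3,4,5-trimethoxyphenoxy)benzene-1,3-dicarboxylic acid F3, which loses CO2 on acidification and warming to give 2-(3,4,5-trimethoxyphenoxy)benzene-1,3,5-triol F4. One equivalent of TIPSCl with imidazole (DMF, −20 °C) should silylate the only hydroxyl without an ortho substituent, the one on ring F C1, to give 5-[tri(propan-2-yl)silyloxy]-2-(3,4,5-trimethoxyphenoxy)benzene-1,3-diol F5. The two remaining hydroxyls are methylated (MeI, K2CO3, acetone) to [3,5-dimethoxy-4-(3,4,5-trimethoxyphenoxy)phenoxy]tri(propan-2-yl)silane F6, and Bu4NF in THF releases the phenol, rejoining the route at 9.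

3. Step 20. Cleavage at fifteen sites may stop short, and the free polyphenol may oxidise in air during purification. Fallback: isolate through the peracetate. Setting out from 33, the crude BBr3 product (34) is acetylated at once (Ac2O, pyridine, rt) to the octadecaacetate of 34 F7, which should be stable and can be purified on silica, where under-cleaved material is removed. Acid methanolysis (HCl generated from AcCl in MeOH, 40 °C, argon) then returns 34 with only volatile by-products.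

Further compounds
F1 | step 2 | 3-methoxy-3-oxo-2-(3,4,5-trimethoxyphenoxy)propanoic acid (racemic) | COC(=O)C(Oc1cc(OC)c(OC)c(OC)c1)C(=O)O
F2 | step 2 | methyl 3-chloro-3-oxo-2-(3,4,5-trimethoxyphenoxy)propanoate (racemic) | COC(=O)C(Oc1cc(OC)c(OC)c(OC)c1)C(Cl)=O
F3 | step 3 | 2,4,6-trihydroxy-5-(3,4,5-trimethoxyphenoxy)benzene-1,3-dicarboxylic acid | OC(=O)c1c(O)c(C(=O)O)c(O)c(Oc2cc(OC)c(OC)c(OC)c2)c1O
F4 | step 3 | 2-(3,4,5-trimethoxyphenoxy)benzene-1,3,5-triol | Oc1cc(O)c(Oc2cc(OC)c(OC)c(OC)c2)c(O)c1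
F5 | step 3 | 5-[tri(propan-2-yl)silyloxy]-2-(3,4,5-trimethoxyphenoxy)benzene-1,3-diol | CC(C)[Si](Oc1cc(O)c(Oc2cc(OC)c(OC)c(OC)c2)c(O)c1)(C(C)C)C(C)C
F6 | step 3 | [3,5-dimethoxy-4-(3,4,5-trimethoxyphenoxy)phenoxy]tri(propan-2-yl)silane | CC(C)[Si](Oc1cc(OC)c(Oc2cc(OC)c(OC)c(OC)c2)c(OC)c1)(C(C)C)C(C)C
F7 | step 20 | octadecaacetate of 34 | CC(=O)Oc1cc(OC(C)=O)c(Oc2cc(OC(C)=O)c(Oc3cc(OC(C)=O)c(OC(C)=O)c(OC(C)=O)c3Oc3cc(OC(C)=O)c(Oc4cc(OC(C)=O)c(OC(C)=O)c(OC(C)=O)c4Oc4cc(OC(C)=O)c(Oc5cc(OC(C)=O)c(OC(C)=O)c(OC(C)=O)c5)c(OC(C)=O)c4)c(OC(C)=O)c3)c(OC(C)=O)c2)c(OC(C)=O)c1
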